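**Retrosynthetic overview**
- The target comes from a tetra-ether biflavone by one BCl3 dealkylation. The pyranone of flavone 2 comes from a crossed Claisen condensation of a phenyl ester (Pd carbonylation of the aryl bromide) with O-dibenzyl phloroacetophenone, followed by cyclodehydration.
- The pyranone of flavone 1 comes from Hoesch acetylation at C4a, C-aroylation with 4-methoxybenzoyl chloride and cyclodehydration onto the oxygen on C8a.
- Ring A of flavone 1 comes from the benzannulation of 3-ethoxycyclobutenone with the triisopropylsilyl ynol ether of the 2-bromo-5-methoxyphenyl unit: C8–C8a and C6–C7 by [2+2], C4a–C8a by six-electron closure. The ynol ether comes from 2-bromo-5-methoxybenzaldehyde.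
- Feature: ring A of flavone 1 (C4a, C5, C6, C7, C8, C8a) is a phloroglucinol whose C8 aryl group lies between O7 and the pyranone oxygen O1 on C8a. O5, para to C8, must be marked differently from these two so that the pyranone closes beside the aryl group (8-aryl, not 6-aryl); the cyclobutenone delivers O5 as an ethyl ether.
- Ring order: ring A of flavone 1 (step 3), ring C of flavone 1 (step 8), ring C of flavone 2 (step 12). Ring A of flavone 2 is bought as phloroacetophenone, and both B rings are intact arenes.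

Key step: step 3

Assumption: the given structure assigns no configuration to the hindered C8–aryl axis, so no atropselection is attempted and the material is made as the racemate.

**Step 1**
Reactants: 1 2-bromo-5-methoxybenzaldehyde
Product: 3 1-bromo-2-ethynyl-4-methoxybenzene, via diazoalkene 2 (not isolated)
Conditions: dimethyl (1-diazo-2-oxopropyl)phosphonate, K2CO3, MeOH, 0 °C to rt
Reagents that add atoms: dimethyl (1-diazo-2-oxopropyl)phosphonate, COP(=O)(OC)C(=[N+]=[N-])C(C)=O
Why: Seyferth–Gilbert homologation in the Ohira–Bestmann form: methanolysis of the reagent gives the diazomethylphosphonate anion, which olefinates the aldehyde to diazoalkene 2, and loss of N2 with 1,2-hydrogen shift should give the alkyne without touching the aryl bromide.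

**Step 2**
Reactants: 3 1-bromo-2-ethynyl-4-methoxybenzene
Product: 6 [(2-bromo-5-methoxyphenyl)ethynyloxy]tri(propan-2-yl)silane, via lithium acetylide 4 (not isolated), via lithium ynolate 5 (not isolated)
Conditions: LiN(SiMe3)2, THF, −78 °C; t-BuOOLi (from t-BuOOH and LiN(SiMe3)2), −78 to 0 °C; i-Pr3SiOTf, −78 °C to rt
Reagents that add atoms: tert-butyl hydroperoxide, CC(C)(C)OO; triisopropylsilyl trifluoromethanesulfonate, CC(C)[Si](OS(=O)(=O)C(F)(F)F)(C(C)C)C(C)C
Why: Electrophilic oxygenation of acetylide 4 by lithium tert-butyl peroxide (Julia ynolate synthesis) should give ynolate 5, which the bulky silyl triflate captures on oxygen; the amide base is too weak a nucleophile for bromine–lithium exchange, and 6 is used at once after filtration through deactivated silica.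

**Step 3**
Reactants: 6 [(2-bromo-5-methoxyphenyl)ethynyloxy]tri(propan-2-yl)silane; 7 3-ethoxycyclobut-2-en-1-one
Product: 12 2-(2-bromo-5-methoxyphenyl)-5-ethoxy-3-[tri(propan-2-yl)silyloxy]phenol, via vinylketene 8 (not isolated), via vinylcyclobutenone 9 (not isolated), via dienylketene 10 (not isolated), via cyclohexadienone 11 (not isolated)
Conditions: 7 (1.2 equiv, syringe pump), PhMe, 120 °C, sealed tube
Reagents that add atoms: none
Why: Proposed new method: heat opens cyclobutenone 7 by four-electron electrocyclic cleavage to 3-ethoxyvinylketene 8, whose electrophilic carbonyl carbon bonds to the nucleophilic aryl-bearing carbon of ynol ether 6 in a [2+2] cycloaddition to give vinylcyclobutenone 9; 9 opens reversibly (four electrons) to dienylketene 10, and a six-electron disrotatory electrocyclisation joins the ketene carbon to the terminal CH2 to close ring A as cyclohexadienone 11, which tautomerises to phenol 12. The closest known reaction is the Danheiser benzannulation of 3-alkyl- and 3-aryl-cyclobutenones with triisopropylsilyl ynol ethers to resorcinol monosilyl ethers; new here is the 3-alkoxy group, which makes 7 a vinylogous ester that should open more slowly (hence 120 °C) yet leaves the ketene carbonyl of 8 electrophilic, because the ether oxygen is only cross-conjugated with it. Three skeletal bonds form, C8–C8a and C6–C7 in the [2+2] step and C4a–C8a in the six-electron closure; no stereocentre is created, and the one in 9 is lost on aromatisation. The one selectivity needed is the regiochemistry of the [2+2], secured by the polarisation of the partners (silyloxy-bearing carbon cationic, aryl-bearing carbon nucleophilic), which puts the aryl group ortho and the silyloxy group meta to the new hydroxyl and leaves the ethoxy group para to the aryl group, at O5. Slow addition keeps 8 dilute, so that capture by 6 should outrun ketene dimerisation and acylation of 12.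

**Step 4**
Reactants: 12 2-(2-bromo-5-methoxyphenyl)-5-ethoxy-3-[tri(propan-2-yl)silyloxy]phenol
Product: 13 2-(2-bromo-5-methoxyphenyl)-5-ethoxybenzene-1,3-diol
Conditions: Bu4NF, AcOH, THF, 0 °C
Reagents that add atoms: none
Why: Fluoride desilylation buffered with acetic acid frees the second aryl-flanked hydroxyl, so the two ring positions open to acylation become equivalent and O7 can later carry a benzyl group that survives Lewis acid, base and palladium.

**Step 5**
Reactants: 13 2-(2-bromo-5-methoxyphenyl)-5-ethoxybenzene-1,3-diol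
Product: 15 1-[3-(2-bromo-5-methoxyphenyl)-6-ethoxy-2,4-dihydroxyphenyl]ethan-1-one, via ketiminium chloride 14 (not isolated)
Conditions: MeCN, ZnCl2, HCl (g), Et2O, 0 °C; then H2O, 90 °C
Reagents that add atoms: acetonitrile, CC#N; water, O
Why: Houben–Hoesch acylation: the nitrilium species attacks the phloroglucinol-type ring at C4 or C6 of 13, which are equivalent and the only free positions, each ortho to an aryl-flanked hydroxyl and to the ethoxy group, and hydrolysis of 14 gives the ketone; the bromoanisole ring is far less nucleophilic.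

**Step 6**
Reactants: 15 1-[3-(2-bromo-5-methoxyphenyl)-6-ethoxy-2,4-dihydroxyphenyl]ethan-1-one
Product: 16 1-[4-(benzyloxy)-3-(2-bromo-5-methoxyphenyl)-6-ethoxy-2-hydroxyphenyl]ethan-1-one
Conditions: BnBr (1.05 equiv), K2CO3, acetone, 56 °C
Reagents that add atoms: benzyl bromide, BrCc1ccccc1
Why: Williamson etherification should be selective for the 4-hydroxyl, because the 2-hydroxyl is hydrogen-bonded to the acetyl carbonyl and flanked on both sides.

**Step 7**
Reactants: 16 1-[4-(benzyloxy)-3-(2-bromo-5-methoxyphenyl)-6-ethoxy-2-hydroxyphenyl]ethan-1-one; 17 4-methoxybenzoyl chloride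
Product: 19 1-[4-(benzyloxy)-3-(2-bromo-5-methoxyphenyl)-6-ethoxy-2-hydroxyphenyl]-3-(4-methoxyphenyl)propane-1,3-dione, via dilithium dianion 18 (not isolated)
Conditions: LiN(SiMe3)2 (3.5 equiv), THF, −78 to −10 °C; 17, −78 °C to rt; 1 M HCl
Reagents that add atoms: none
Why: One-pot Baker–Venkataraman-type diketone synthesis: phenoxide–enolate 18 is C-aroylated by 17, any O-aroyl ester rearranges under the excess base, and the product is stored as its enolate until the acid quench.

**Step 8**
Reactants: 19 1-[4-(benzyloxy)-3-(2-bromo-5-methoxyphenyl)-6-ethoxy-2-hydroxyphenyl]-3-(4-methoxyphenyl)propane-1,3-dione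
Product: 20 7-(benzyloxy)-8-(2-bromo-5-methoxyphenyl)-5-ethoxy-2-(4-methoxyphenyl)-4H-chromen-4-one
Conditions: TsOH·H2O (cat.), PhMe, 100 °C
Reagents that add atoms: none
Why: Acid-catalysed cyclodehydration (6-exo-trig hemiketal, then loss of water) closes the pyranone onto the only free oxygen, the one on C8a beside the aryl group, since O5 is an ethyl ether and O7 a benzyl ether.

**Step 9**
Reactants: 20 7-(benzyloxy)-8-(2-bromo-5-methoxyphenyl)-5-ethoxy-2-(4-methoxyphenyl)-4H-chromen-4-one
Product: 21 phenyl 2-[7-(benzyloxy)-5-ethoxy-2-(4-methoxyphenyl)-4-oxo-4H-chromen-8-yl]-4-methoxybenzoate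
Conditions: HCO2Ph, Pd(OAc)2 (cat.), P(t-Bu)3·HBF4 (cat.), Et3N, MeCN–PhMe, 80 °C
Reagents that add atoms: phenyl formate, O=COc1ccccc1
Why: Palladium-catalysed aryloxycarbonylation: Et3N splits phenyl formate into CO and phenol, zerovalent palladium inserts into the C–Br bond, CO insertion and capture by phenoxide give the activated ester, and the benzyl group on O7 blocks lactonisation of the acyl-palladium species.

**Step 10**
Reactants: 22 1-(2,4,6-trihydroxyphenyl)ethan-1-one
Product: 23 1-[2,4-bis(benzyloxy)-6-hydroxyphenyl]ethan-1-one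
Conditions: BnBr (2.1 equiv), K2CO3, DMF, rt
Reagents that add atoms: benzyl bromide, BrCc1ccccc1
Why: Williamson etherification stops at the dibenzyl ether because the last hydroxyl is hydrogen-bonded to the acetyl carbonyl.

**Step 11**
Reactants: 21 phenyl 2-[7-(benzyloxy)-5-ethoxy-2-(4-methoxyphenyl)-4-oxo-4H-chromen-8-yl]-4-methoxybenzoate; 23 1-[2,4-bis(benzyloxy)-6-hydroxyphenyl]ethan-1-one
Product: 25 1-[2,4-bis(benzyloxy)-6-hydroxyphenyl]-3-{2-[7-(benzyloxy)-5-ethoxy-2-(4-methoxyphenyl)-4-oxo-4H-chromen-8-yl]-4-methoxyphenyl}propane-1,3-dione, via dilithium dianion 24 (not isolated)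
Conditions: 23 (2 equiv), LiN(SiMe3)2 (4.2 equiv), THF, −78 to −20 °C; 21, −78 °C to rt; 1 M HCl
Reagents that add atoms: none
Why: Crossed Claisen condensation: dianion 24 is C-acylated by the phenyl ester with loss of phenoxide, the diketone is held as its enolate, and the chromone carbonyl of 21, a vinylogous ester, should be a much poorer electrophile at low temperature.

**Step 12**
Reactants: 25 1-[2,4-bis(benzyloxy)-6-hydroxyphenyl]-3-{2-[7-(benzyloxy)-5-ethoxy-2-(4-methoxyphenyl)-4-oxo-4H-chromen-8-yl]-4-methoxyphenyl}propane-1,3-dione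
Product: 26 7-(benzyloxy)-8-{2-[5,7-bis(benzyloxy)-4-oxo-4H-chromen-2-yl]-5-methoxyphenyl}-5-ethoxy-2-(4-methoxyphenyl)-4H-chromen-4-one
Conditions: TsOH·H2O (cat.), PhMe, 100 °C
Reagents that add atoms: none
Why: Cyclodehydration as in step 8: the single free hydroxyl adds to the carbonyl on the linking aryl ring and water is lost, which closes the pyranone of flavone 2 with its C2 on that ring.

**Step 13**
Reactants: 26 7-(benzyloxy)-8-{2-[5,7-bis(benzyloxy)-4-oxo-4H-chromen-2-yl]-5-methoxyphenyl}-5-ethoxy-2-(4-methoxyphenyl)-4H-chromen-4-one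
Product: 27 8-[2-(5,7-dihydroxy-4-oxo-4H-chromen-2-yl)-5-methoxyphenyl]-5,7-dihydroxy-2-(4-methoxyphenyl)-4H-chromen-4-one
Conditions: BCl3 (excess), C6HMe5, CH2Cl2, −78 °C to rt; then H2O
Reagents that add atoms: none
Why: Lewis-acid ether cleavage: BCl3 with pentamethylbenzene as cation scavenger removes the three benzyl groups cold, and on warming the ethyl group on O5 is cleaved through the boron chelate between O5 and the C4 carbonyl, whereas the two unchelated aryl methyl ethers should not react with BCl3 at or below room temperature.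

**Compound list**
1 | 2-bromo-5-methoxybenzaldehyde | COc1ccc(Br)c(C=O)c1 | starting material
2 | 1-bromo-2-(2-diazoethenyl)-4-methoxybenzene | COc1ccc(Br)c(C=C=[N+]=[N-])c1 | intermediate
3 | 1-bromo-2-ethynyl-4-methoxybenzene | COc1ccc(Br)c(C#C)c1 | intermediate
4 | lithium (2-bromo-5-methoxyphenyl)ethynide | COc1ccc(Br)c(C#[C-])c1.[Li+] | intermediate
5 | lithium 2-(2-bromo-5-methoxyphenyl)ethynolate | COc1ccc(Br)c(C#C[O-])c1.[Li+] | intermediate
6 | [(2-bromo-5-methoxyphenyl)ethynyloxy]tri(propan-2-yl)silane | COc1ccc(Br)c(C#CO[Si](C(C)C)(C(C)C)C(C)C)c1 | intermediate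
7 | 3-ethoxycyclobut-2-en-1-one | CCOC1=CC(=O)C1 | starting material
8 | 3-ethoxybuta-1,3-dien-1-one | C=C(OCC)C=C=O | intermediate
9 | 2-(2-bromo-5-methoxyphenyl)-4-(1-ethoxyethenyl)-3-[tri(propan-2-yl)silyloxy]cyclobut-2-en-1-one (racemic) | CCOC(=C)C1C(=O)C(c2cc(OC)ccc2Br)=C1O[Si](C(C)C)(C(C)C)C(C)C | intermediate
10 | (3E)-2-(2-bromo-5-methoxyphenyl)-5-ethoxy-3-[tri(propan-2-yl)silyloxy]hexa-1,3,5-trien-1-one | O=C=C(c1cc(OC)ccc1Br)/C(O[Si](C(C)C)(C(C)C)C(C)C)=C\C(OCC)=C | intermediate
11 | 2-(2-bromo-5-methoxyphenyl)-5-ethoxy-3-[tri(propan-2-yl)silyloxy]cyclohexa-2,4-dien-1-one | CCOC1=CC(O[Si](C(C)C)(C(C)C)C(C)C)=C(c2cc(OC)ccc2Br)C(=O)C1 | intermediate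
12 | 2-(2-bromo-5-methoxyphenyl)-5-ethoxy-3-[tri(propan-2-yl)silyloxy]phenol | CCOc1cc(O)c(-c2cc(OC)ccc2Br)c(O[Si](C(C)C)(C(C)C)C(C)C)c1 | intermediate
13 | 2-(2-bromo-5-methoxyphenyl)-5-ethoxybenzene-1,3-diol | CCOc1cc(O)c(-c2cc(OC)ccc2Br)c(O)c1 | intermediate
14 | 1-[3-(2-bromo-5-methoxyphenyl)-6-ethoxy-2,4-dihydroxyphenyl]ethan-1-iminium chloride | CC(=[NH2+])c1c(OCC)cc(O)c(-c2cc(OC)ccc2Br)c1O.[Cl-] | intermediate
15 | 1-[3-(2-bromo-5-methoxyphenyl)-6-ethoxy-2,4-dihydroxyphenyl]ethan-1-one | CC(=O)c1c(OCC)cc(O)c(-c2cc(OC)ccc2Br)c1O | intermediate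
16 | 1-[4-(benzyloxy)-3-(2-bromo-5-methoxyphenyl)-6-ethoxy-2-hydroxyphenyl]ethan-1-one | CC(=O)c1c(OCC)cc(OCc2ccccc2)c(-c2cc(OC)ccc2Br)c1O | intermediate
17 | 4-methoxybenzoyl chloride | COc1ccc(C(Cl)=O)cc1 | starting material
18 | dilithium phenoxide–enolate of 16 | [Li+].[Li+].C=C([O-])c1c(OCC)cc(OCc2ccccc2)c(-c2cc(OC)ccc2Br)c1[O-] | intermediate
19 | 1-[4-(benzyloxy)-3-(2-bromo-5-methoxyphenyl)-6-ethoxy-2-hydroxyphenyl]-3-(4-methoxyphenyl)propane-1,3-dione | COc1ccc(C(=O)CC(=O)c2c(OCC)cc(OCc3ccccc3)c(-c3cc(OC)ccc3Br)c2O)cc1 | intermediate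
20 | 7-(benzyloxy)-8-(2-bromo-5-methoxyphenyl)-5-ethoxy-2-(4-methoxyphenyl)-4H-chromen-4-one | CCOc1cc(OCc2ccccc2)c(-c2cc(OC)ccc2Br)c2oc(-c3ccc(OC)cc3)cc(=O)c12 | intermediate
21 | phenyl 2-[7-(benzyloxy)-5-ethoxy-2-(4-methoxyphenyl)-4-oxo-4H-chromen-8-yl]-4-methoxybenzoate | CCOc1cc(OCc2ccccc2)c(-c2cc(OC)ccc2C(=O)Oc2ccccc2)c2oc(-c3ccc(OC)cc3)cc(=O)c12 | intermediate
22 | 1-(2,4,6-trihydroxyphenyl)ethan-1-one | CC(=O)c1c(O)cc(O)cc1O | starting material
23 | 1-[2,4-bis(benzyloxy)-6-hydroxyphenyl]ethan-1-one | CC(=O)c1c(O)cc(OCc2ccccc2)cc1OCc1ccccc1 | intermediate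
24 | dilithium phenoxide–enolate of 23 | [Li+].[Li+].C=C([O-])c1c([O-])cc(OCc2ccccc2)cc1OCc1ccccc1 | intermediate
25 | 1-[2,4-bis(benzyloxy)-6-hydroxyphenyl]-3-{2-[7-(benzyloxy)-5-ethoxy-2-(4-methoxyphenyl)-4-oxo-4H-chromen-8-yl]-4-methoxyphenyl}propane-1,3-dione | CCOc1cc(OCc2ccccc2)c(-c2cc(OC)ccc2C(=O)CC(=O)c2c(O)cc(OCc3ccccc3)cc2OCc2ccccc2)c2oc(-c3ccc(OC)cc3)cc(=O)c12 | intermediate
26 | 7-(benzyloxy)-8-{2-[5,7-bis(benzyloxy)-4-oxo-4H-chromen-2-yl]-5-methoxyphenyl}-5-ethoxy-2-(4-methoxyphenyl)-4H-chromen-4-one | CCOc1cc(OCc2ccccc2)c(-c2cc(OC)ccc2-c2cc(=O)c3c(OCc4ccccc4)cc(OCc4ccccc4)cc3o2)c2oc(-c3ccc(OC)cc3)cc(=O)c12 | intermediate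
27 | 8-[2-(5,7-dihydroxy-4-oxo-4H-chromen-2-yl)-5-methoxyphenyl]-5,7-dihydroxy-2-(4-methoxyphenyl)-4H-chromen-4-one | COc1ccc(-c2cc(=O)c3c(O)cc(O)c(-c4cc(OC)ccc4-c4cc(=O)c5c(O)cc(O)cc5o4)c3o2)cc1 | target

**Step count**
Total: 13 steps. Longest linear sequence: 12 steps (steps 1 to 9 and 11 to 13, from 1); step 10 is a one-step side branch.

**Steps most likely to fail**

Step 3 (Proposed new method). The vinylogous-ester cyclobutenone may open so slowly that the ynol ether decomposes thermally first. The vinylketene may also be lost to dimerisation or to acylation of the product phenol. The fallback uses only known reaction types, sets out from 22 and comes back to the route at 16.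
- Mono-benzylation of the most acidic 4-hydroxyl (BnBr 1 equiv, K2CO3, acetone) should give 1-[4-(benzyloxy)-2,6-dihydroxyphenyl]ethan-1-one F1.
- Ethylation of one of the two equivalent hydroxyls (EtI, K2CO3, DMF) should give 1-[4-(benzyloxy)-2-ethoxy-6-hydroxyphenyl]ethan-1-one F2.
- Iodination ortho to the free hydroxyl (benzyltrimethylammonium dichloroiodate, NaHCO3, CH2Cl2–MeOH) should give 1-[4-(benzyloxy)-6-ethoxy-2-hydroxy-3-iodophenyl]ethan-1-one F3. The site of iodination would need to be confirmed, because the other free position would lead to the 6-aryl series.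
- Suzuki–Miyaura coupling of F3 with (2-bromo-5-methoxyphenyl)boronic acid (Pd(PPh3)4, K2CO3, dioxane–H2O, 70 °C), selective for the C–I bond over the C–Br bond of the boronic acid, should give 16.

Step 11. The lithium enolate may add to the chromone of 21 (conjugate or carbonyl addition), or acyl transfer at the crowded ortho-biaryl ester may stall. The fallback replaces the intermolecular condensation by an intramolecular acyl shift, sets out from 21 and comes back at 25.
- Hydrolysis (LiOH, THF–H2O, rt) should give 2-[7-(benzyloxy)-5-ethoxy-2-(4-methoxyphenyl)-4-oxo-4H-chromen-8-yl]-4-methoxybenzoic acid F4.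
- Esterification of F4 with the hydroxyl of 23 (EDC·HCl, DMAP, CH2Cl2) should give 2-acetyl-3,5-bis(benzyloxy)phenyl 2-[7-(benzyloxy)-5-ethoxy-2-(4-methoxyphenyl)-4-oxo-4H-chromen-8-yl]-4-methoxybenzoate F5.
- Baker–Venkataraman O-to-C acyl shift of F5 (KOH, pyridine, 50 °C) should give 25.

Step 13. Cleavage of the chelated ethyl ether may remain incomplete at temperatures that spare the methyl ethers, or benzyl cations may alkylate the phloroglucinol rings. The fallback separates the two tasks, sets out from 26 and comes back at 27.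
- Hydrogenolysis (H2, Pd/C, THF–MeOH, rt) should remove the three benzyl groups and give 8-[2-(5,7-dihydroxy-4-oxo-4H-chromen-2-yl)-5-methoxyphenyl]-5-ethoxy-7-hydroxy-2-(4-methoxyphenyl)-4H-chromen-4-one F6.
- Chelation-directed dealkylation of F6 with MgI2·OEt2 (PhMe–Et2O, 70 °C), in which iodide attacks only the ethyl group held in the magnesium chelate with the C4 carbonyl, should give 27.

**Further compounds**
F1 | step 3 | 1-[4-(benzyloxy)-2,6-dihydroxyphenyl]ethan-1-one | CC(=O)c1c(O)cc(OCc2ccccc2)cc1O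
F2 | step 3 | 1-[4-(benzyloxy)-2-ethoxy-6-hydroxyphenyl]ethan-1-one | CCOc1cc(OCc2ccccc2)cc(O)c1C(C)=O
F3 | step 3 | 1-[4-(benzyloxy)-6-ethoxy-2-hydroxy-3-iodophenyl]ethan-1-one | CCOc1cc(OCc2ccccc2)c(I)c(O)c1C(C)=O
F4 | step 11 | 2-[7-(benzyloxy)-5-ethoxy-2-(4-methoxyphenyl)-4-oxo-4H-chromen-8-yl]-4-methoxybenzoic acid | CCOc1cc(OCc2ccccc2)c(-c2cc(OC)ccc2C(=O)O)c2oc(-c3ccc(OC)cc3)cc(=O)c12
F5 | step 11 | 2-acetyl-3,5-bis(benzyloxy)phenyl 2-[7-(benzyloxy)-5-ethoxy-2-(4-methoxyphenyl)-4-oxo-4H-chromen-8-yl]-4-methoxybenzoate | CCOc1cc(OCc2ccccc2)c(-c2cc(OC)ccc2C(=O)Oc2cc(OCc3ccccc3)cc(OCc3ccccc3)c2C(C)=O)c2oc(-c3ccc(OC)cc3)cc(=O)c12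
F6 | step 13 | 8-[2-(5,7-dihydroxy-4-oxo-4H-chromen-2-yl)-5-methoxyphenyl]-5-ethoxy-7-hydroxy-2-(4-methoxyphenyl)-4H-chromen-4-one | CCOc1cc(O)c(-c2cc(OC)ccc2-c2cc(=O)c3c(O)cc(O)cc3o2)c2oc(-c3ccc(OC)cc3)cc(=O)c12
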